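Reagent in the blue run starts at zero, so the first hours are a start-up: the reading at 2.00 h is 3.5%, and from 4.00 h the readings run nearly straight.

| flask | substrate | gas | remark | time |
|---|---|---|---|---|
| blue | 11 mM | 4 mM (held) | run made earlier |  |
| south-west | 30 mM | 4.0 mM (held) |  | 30 h |
| east | 10 mM | 4.0 mM (held) |  | 30 h |
| north-east | 40 mM | 4.0 mM (held) |  | 30 h |
| south-east | 3.0 mM | 4.0 mM (held) |  | 30 h |
| north-west | 20 mM | 4.0 mM (held) |  | 30 h |

blue run (percent of the substrate charged)

| time / h | product / % |
|---|---|
| 2.00 | 3.5 |
| 4.00 | 10.5 |
| 6.00 | 16.4 |
| 8.00 | 20.4 |
| 10.0 | 27.1 |

(standard deviation of a reading: 1 percentage point)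

- amounts and yields of product count crystals too
- given per volume of solution although it is solid: crystals
- at the start none of reagent is dissolved
- the earlier runs were read with a standard deviation of 1 percentage point
- on the list of suspects stand: gas <-> reagent; crystals <-> product; substrate <-> reactive form; reagent + reactive form -> product

- the flasks by amount of product, in percent of the substrate charged, highest first, at 30 h (south-west / east / north-east / south-east / north-west)
- the amount of product, in percent of the substrate charged of the flask you put first, at 30 h
- the amount of product, in percent of the substrate charged of the flask you put last, at 30 h

The next rung of the ladder is the steady consumption of substrate. Its measure is the fractional rate, the share of unreacted charge turned into product per hour (a pseudo-first-order constant while [reagent] holds steady). Read between 4.00 h and 10.0 h, it is 0.0342 h⁻¹. Its time scale is 29.2 h, so the start-up is over early, while the asked 30 h is about one such time. Carried on from the reading at 4.00 h, this gives 63.2% of the charge as product.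

That figure is the large term of my own reckoning; the small term is the deficit, the held 4.0 mM minus [reagent]. After the start-up the blue run draws reagent at the fractional rate times what is left of its charge, about 0.274 mM h⁻¹ at 10.0 h. The step to product uses reagent and reactive form together, so with gas uptake unchanged a larger charge pulls [reagent] down and the fractional rate with it, and the blue value can't simply be carried over to north-east. One run does not show how fast gas is taken up, so I expect yields near 63.2% at small charges, falling somewhat as the charge rises.

The forecast has the order south-east > east > north-west > south-west > north-east, from 80% down to 33%, a far wider spread than mine, on the ground that “percent yield should fall as substrate rises”.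

The flasks stand as south-east > east > north-west > south-west > north-east, the forecast's order, from 69.1% in south-east to 57.9% in north-east, with [reagent] at 3.94 mM and 3.13 mM at 30.0 h.

    gas ⇌ reagent, rate k1*(csat - [reagent]) (kL = 0.0112 min⁻¹)
    crystals ⇌ product, rate k2*(cs2 - [product]) while solid is left; crystals form when [product] > cs2 (solubility = 4.40 mM, k = 0.174 min⁻¹)
    substrate ⇌ reactive form (K = 0.160, k = 0.0125 min⁻¹)
    reagent + reactive form → product (k = 1.34 L mol⁻¹ min⁻¹)

Taken at 30.0 h, the fractional rate at its blue value times substrate and reactive form gives the draw, and dividing that draw by the uptake constant, 0.672 h⁻¹, gives the deficit. In north-east, substrate and reactive form hold 16.8 mM, so the deficit is 0.857 mM and [reagent] reckons to 3.14 mM, against 3.13 mM in the flask. In east, the deficit is 0.168 mM, so [reagent] reckons to 3.83 mM, against 3.79 mM in the flask.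

All runs are simulated from invented constants, and the scatter is random.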